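Ring C is treated as a masked cyclohex-2-enone: its hydroxyl-bearing carbon is the ketone carbon, the adjacent carbon carrying the ether oxygen to ring B is the saturated alpha carbon, and the carbon para to the hydroxyl, which holds the CH2CH2 link to ring D, is the gamma carbon. A single Robinson annulation joins aryloxyacetoacetate 6 (rings A and B with the ether oxygen in place) to 2-methylene aldehyde 12 (ring D and its chain), making two C–C bonds and closing ring C with all three substituents correctly placed. Dealkoxycarbonylation, dehydrogenation and demethylation finish the synthesis. Both partners are assembled by Sonogashira coupling and hydrogenation.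

Key step: step 8

Remark on the chemistry: the target has no stereocentre. Compounds 6 and 13 to 16 carry sp3 stereocentres that are formed without control (racemic, diastereomer mixtures where two are present); all of them disappear when ring C becomes aromatic.

Step 1
Reactants: 1 3-ethynylanisole (1-ethynyl-3-methoxybenzene); 2 4-iodophenol
Product: 3 4-[(3-methoxyphenyl)ethynyl]phenol
Conditions: Pd(PPh3)2Cl2 (2 mol%), CuI (4 mol%), Et3N, THF, degassed, rt → 50 °C
Reagents that add atoms: none
Why: Sonogashira coupling; the aryl iodide adds oxidatively to zerovalent palladium, the copper acetylide transmetalates, and the free phenol is tolerated under amine base.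

Step 2
Reactants: 3 4-[(3-methoxyphenyl)ethynyl]phenol
Product: 4 4-[2-(3-methoxyphenyl)ethyl]phenol
Conditions: H2 (1 atm), 10% Pd/C, EtOAc–MeOH, rt
Reagents that add atoms: none
Why: Heterogeneous catalytic hydrogenation should saturate the diaryl alkyne to the bibenzyl, while the phenol and the aryl methyl ether are inert.

Step 3
Reactants: 4 4-[2-(3-methoxyphenyl)ethyl]phenol; 5 ethyl 2-chloro-3-oxobutanoate (ethyl 2-chloroacetoacetate)
Product: 6 ethyl 2-[4-[2-(3-methoxyphenyl)ethyl]phenoxy]-3-oxobutanoate (racemic)
Conditions: K2CO3, acetone, reflux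
Reagents that add atoms: none
Why: Williamson-type SN2 O-alkylation; the phenoxide displaces a chloride activated by two flanking carbonyl groups, so the ortho-oxygenated diaryl ether of ring C needs no aryl–oxygen coupling.

Step 4
Reactants: 7 2-iodo-1,4-dimethoxybenzene; 8 but-3-yn-1-ol
Product: 9 4-(2,5-dimethoxyphenyl)but-3-yn-1-ol
Conditions: Pd(PPh3)2Cl2 (2 mol%), CuI (4 mol%), Et3N, THF, degassed, 50 °C
Reagents that add atoms: none
Why: Sonogashira coupling of an aryl iodide with a terminal alkyne; the free primary alcohol does not interfere.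

Step 5
Reactants: 9 4-(2,5-dimethoxyphenyl)but-3-yn-1-ol
Product: 10 4-(2,5-dimethoxyphenyl)butan-1-ol
Conditions: H2 (1 atm), 10% Pd/C, EtOAc, rt
Reagents that add atoms: none
Why: Catalytic hydrogenation of the alkyne to the saturated chain; the non-benzylic alcohol is not hydrogenolysed.

Step 6
Reactants: 10 4-(2,5-dimethoxyphenyl)butan-1-ol
Product: 11 4-(2,5-dimethoxyphenyl)butanal
Conditions: Dess–Martin periodinane, CH2Cl2, 0 °C → rt
Reagents that add atoms: none
Why: Dess–Martin oxidation should stop cleanly at the aldehyde and leave the electron-rich dimethoxyarene untouched.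

Step 7
Reactants: 11 4-(2,5-dimethoxyphenyl)butanal
Product: 12 4-(2,5-dimethoxyphenyl)-2-methylidenebutanal
Conditions: aq. HCHO (37%), pyrrolidine (10 mol%), EtCO2H (10 mol%), i-PrOH, 45 °C
Reagents that add atoms: formaldehyde, C=O
Why: Amine-catalysed Mannich condensation and elimination (alpha-methylenation of an aldehyde); the enamine of 11 adds to the formaldehyde iminium ion and loss of the amine gives the 2-alkylacrolein.

Step 8
Reactants: 6 ethyl 2-[4-[2-(3-methoxyphenyl)ethyl]phenoxy]-3-oxobutanoate; 12 4-(2,5-dimethoxyphenyl)-2-methylidenebutanal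
Product: 15 ethyl 5-[2-(2,5-dimethoxyphenyl)ethyl]-1-[4-[2-(3-methoxyphenyl)ethyl]phenoxy]-2-oxocyclohex-3-ene-1-carboxylate (racemic diastereomer mixture), via Michael adduct 13 (not isolated), via aldol adduct 14 (not isolated)
Conditions: Et3N (0.2 equiv), toluene, 0 °C → rt; then pyrrolidine (0.3 equiv), AcOH (0.3 equiv), 60 °C
Reagents that add atoms: none
Why: The amine base forms the stabilised enolate of 6 at its only doubly activated carbon, which adds in conjugate fashion to the terminal CH2 of enal 12 to give keto aldehyde 13; pyrrolidinium acetate then drives the intramolecular aldol of the methyl ketone onto the aldehyde (14) and the dehydration to the conjugated enone 15. The closest known reaction type is the Robinson annulation of alpha-substituted beta-keto esters with acrolein and 2-alkylacroleins. Ring C closes by a 6-(enolendo)-exo-trig aldol, because both enol carbons lie inside the new ring. The quaternary carbon C1 and the chain-bearing carbon C5 are formed without control as a diastereomer mixture, which is harmless because both become sp2 on aromatisation. The regiochemistry that the step needs is fixed by the substrate: after the Michael addition the carbon between the two carbonyls is quaternary, so the ketone can enolise only towards its methyl group, and closure from the aldehyde alpha carbon would give a four-membered ring.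

Step 9
Reactants: 15 ethyl 5-[2-(2,5-dimethoxyphenyl)ethyl]-1-[4-[2-(3-methoxyphenyl)ethyl]phenoxy]-2-oxocyclohex-3-ene-1-carboxylate
Product: 16 4-[2-(2,5-dimethoxyphenyl)ethyl]-6-[4-[2-(3-methoxyphenyl)ethyl]phenoxy]cyclohex-2-en-1-one (racemic diastereomer mixture)
Conditions: LiCl (3 equiv), H2O (2 equiv), DMSO, 150 °C
Reagents that add atoms: none
Why: Krapcho dealkoxycarbonylation; chloride dealkylates the beta-keto ester, the carboxylate loses CO2 and water protonates the enolate, under near-neutral conditions that avoid retro-Claisen opening of the non-enolisable keto ester; the new CH(OAr) centre forms as a mixture and is erased in step 10.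

Step 10
Reactants: 16 4-[2-(2,5-dimethoxyphenyl)ethyl]-6-[4-[2-(3-methoxyphenyl)ethyl]phenoxy]cyclohex-2-en-1-one
Product: 18 4-[2-(2,5-dimethoxyphenyl)ethyl]-2-[4-[2-(3-methoxyphenyl)ethyl]phenoxy]phenol, via cyclohexadienone 17 (not isolated)
Conditions: Pd(OCOCF3)2 (5 mol%), 2-(dimethylamino)pyridine (10 mol%), TsOH·H2O (20 mol%), O2 (1 atm), DMSO, 80 °C
Reagents that add atoms: none
Why: Aerobic dehydrogenation of a cyclohexenone by divalent palladium; a palladium enolate at C6 undergoes beta-hydride elimination to the cross-conjugated dienone 17, which tautomerises to the phenol, and O2 reoxidises the zerovalent palladium.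

Step 11
Reactants: 18 4-[2-(2,5-dimethoxyphenyl)ethyl]-2-[4-[2-(3-methoxyphenyl)ethyl]phenoxy]phenol
Product: 19 2-[2-[4-hydroxy-3-[4-[2-(3-hydroxyphenyl)ethyl]phenoxy]phenyl]ethyl]benzene-1,4-diol (target, CNP0300581.0)
Conditions: BBr3 (6 equiv), CH2Cl2, −78 °C → rt; then H2O, 0 °C, under argon
Reagents that add atoms: none
Why: Lewis-acid cleavage of aryl methyl ethers by BBr3 (bromide attacks the methyl group of the boron-complexed ether); the diaryl ether and the bibenzyl links are inert, and an oxygen-free work-up protects the hydroquinone of ring D.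

Compound list
1 | 3-ethynylanisole (1-ethynyl-3-methoxybenzene) | COc1cccc(C#C)c1 | starting material
2 | 4-iodophenol | Oc1ccc(I)cc1 | starting material
3 | 4-[(3-methoxyphenyl)ethynyl]phenol | COc1cccc(C#Cc2ccc(O)cc2)c1 | intermediate
4 | 4-[2-(3-methoxyphenyl)ethyl]phenol | COc1cccc(CCc2ccc(O)cc2)c1 | intermediate
5 | ethyl 2-chloro-3-oxobutanoate | CCOC(=O)C(Cl)C(C)=O | starting material
6 | ethyl 2-[4-[2-(3-methoxyphenyl)ethyl]phenoxy]-3-oxobutanoate (racemic) | CCOC(=O)C(Oc1ccc(CCc2cccc(OC)c2)cc1)C(C)=O | intermediate
7 | 2-iodo-1,4-dimethoxybenzene | COc1ccc(OC)c(I)c1 | starting material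
8 | but-3-yn-1-ol | OCCC#C | starting material
9 | 4-(2,5-dimethoxyphenyl)but-3-yn-1-ol | COc1ccc(OC)c(C#CCCO)c1 | intermediate
10 | 4-(2,5-dimethoxyphenyl)butan-1-ol | COc1ccc(OC)c(CCCCO)c1 | intermediate
11 | 4-(2,5-dimethoxyphenyl)butanal | COc1ccc(OC)c(CCCC=O)c1 | intermediate
12 | 4-(2,5-dimethoxyphenyl)-2-methylidenebutanal | C=C(CCc1cc(OC)ccc1OC)C=O | intermediate
13 | ethyl 2-acetyl-6-(2,5-dimethoxyphenyl)-4-formyl-2-[4-[2-(3-methoxyphenyl)ethyl]phenoxy]hexanoate (Michael adduct, diastereomer mixture, not isolated) | CCOC(=O)C(Oc1ccc(CCc2cccc(OC)c2)cc1)(CC(CCc1cc(OC)ccc1OC)C=O)C(C)=O | intermediate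
14 | ethyl 5-[2-(2,5-dimethoxyphenyl)ethyl]-4-hydroxy-1-[4-[2-(3-methoxyphenyl)ethyl]phenoxy]-2-oxocyclohexane-1-carboxylate (aldol adduct, diastereomer mixture, not isolated) | CCOC(=O)C1(Oc2ccc(CCc3cccc(OC)c3)cc2)CC(CCc2cc(OC)ccc2OC)C(O)CC1=O | intermediate
15 | ethyl 5-[2-(2,5-dimethoxyphenyl)ethyl]-1-[4-[2-(3-methoxyphenyl)ethyl]phenoxy]-2-oxocyclohex-3-ene-1-carboxylate (racemic, diastereomer mixture) | CCOC(=O)C1(Oc2ccc(CCc3cccc(OC)c3)cc2)CC(CCc2cc(OC)ccc2OC)C=CC1=O | intermediate
16 | 4-[2-(2,5-dimethoxyphenyl)ethyl]-6-[4-[2-(3-methoxyphenyl)ethyl]phenoxy]cyclohex-2-en-1-one (racemic, diastereomer mixture) | COc1cccc(CCc2ccc(OC3CC(CCc4cc(OC)ccc4OC)C=CC3=O)cc2)c1 | intermediate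
17 | 4-[2-(2,5-dimethoxyphenyl)ethyl]-2-[4-[2-(3-methoxyphenyl)ethyl]phenoxy]cyclohexa-2,5-dien-1-one (not isolated) | COc1cccc(CCc2ccc(OC3=CC(CCc4cc(OC)ccc4OC)C=CC3=O)cc2)c1 | intermediate
18 | 4-[2-(2,5-dimethoxyphenyl)ethyl]-2-[4-[2-(3-methoxyphenyl)ethyl]phenoxy]phenol | COc1cccc(CCc2ccc(Oc3cc(CCc4cc(OC)ccc4OC)ccc3O)cc2)c1 | intermediate
19 | 2-[2-[4-hydroxy-3-[4-[2-(3-hydroxyphenyl)ethyl]phenoxy]phenyl]ethyl]benzene-1,4-diol | Oc1cccc(CCc2ccc(Oc3cc(CCc4cc(O)ccc4O)ccc3O)cc2)c1 | target

Total step count: 11.
Longest linear sequence: 8 steps (steps 4, 5, 6, 7, 8, 9, 10, 11, from 7 and 8 to 19).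

Steps most likely to fail

Step 8. Base-induced oligomerisation of the 2-alkylacrolein may outrun a slow, reversible conjugate addition of the hindered tertiary donor, so that the enal is consumed before ring closure. The fallback sets out from aldehyde 11 and keto ester 6 and returns at 15, and it never handles the free enal. Aldehyde 11 is treated with dimethylmethylideneammonium iodide in CH2Cl2 at rt to give the Mannich base 2-[(dimethylamino)methyl]-4-(2,5-dimethoxyphenyl)butanal F1, kept as its hydroiodide. This salt is then stirred with 6 and Et3N in toluene at rt to 40 °C, so that dimethylamine is lost slowly and the enal is trapped as it forms (classical Mannich-base variant of the Robinson annulation). Pyrrolidine and AcOH at 60 °C then close the ring through 13 and 14 to 15.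

Step 10. The catalytic cycle may stall through aggregation of reduced palladium before the alpha-aryloxy enone is fully dehydrogenated. The fallback sets out from 16 and returns at 18. Kinetic deprotonation at the aryloxy-bearing carbon with LiN(i-Pr)2 in THF at −78 °C and trapping with PhSeCl should give 4-[2-(2,5-dimethoxyphenyl)ethyl]-6-[4-[2-(3-methoxyphenyl)ethyl]phenoxy]-6-(phenylselanyl)cyclohex-2-en-1-one F2. Oxidation with H2O2 and pyridine in CH2Cl2 at 0 °C to rt gives the corresponding selenoxide, 6-(benzeneseleninyl)-4-[2-(2,5-dimethoxyphenyl)ethyl]-6-[4-[2-(3-methoxyphenyl)ethyl]phenoxy]cyclohex-2-en-1-one F3, which is not isolated. Its syn-elimination delivers dienone 17, and tautomerisation gives 18.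

Step 3. Deprotonation and self-condensation of the chloro keto ester by the carbonate base may compete with displacement of chloride by the phenoxide, and the product may be deacetylated. The fallback sets out from 4 and returns at 6. Ethyl acetoacetate is converted with 4-acetamidobenzenesulfonyl azide and Et3N in MeCN into ethyl 2-diazo-3-oxobutanoate F4. Rh2(OAc)4 (1 mol%) in CH2Cl2 at reflux then inserts the derived carbenoid into the O–H bond of phenol 4, which gives 6 under neutral conditions with loss of nitrogen.

Further compounds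
F1 | step 8 | 2-[(dimethylamino)methyl]-4-(2,5-dimethoxyphenyl)butanal | CN(C)CC(CCc1cc(OC)ccc1OC)C=O
F2 | step 10 | 4-[2-(2,5-dimethoxyphenyl)ethyl]-6-[4-[2-(3-methoxyphenyl)ethyl]phenoxy]-6-(phenylselanyl)cyclohex-2-en-1-one | COc1cccc(CCc2ccc(OC3(CC(CCc4cc(OC)ccc4OC)C=CC3=O)[Se]c3ccccc3)cc2)c1
F3 | step 10 | 6-(benzeneseleninyl)-4-[2-(2,5-dimethoxyphenyl)ethyl]-6-[4-[2-(3-methoxyphenyl)ethyl]phenoxy]cyclohex-2-en-1-one | COc1cccc(CCc2ccc(OC3(CC(CCc4cc(OC)ccc4OC)C=CC3=O)[Se](=O)c3ccccc3)cc2)c1
F4 | step 3 | ethyl 2-diazo-3-oxobutanoate | CCOC(=O)C(=[N+]=[N-])C(C)=O
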